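**Retrosynthetic overview**
- Target ⇒ its 3‑O‑benzyl ether; the last operation is a C–O cleavage by hydrogenolysis.
- Key disconnection: the aryl C8–O bond. The butanoyloxy group is put directly onto C8–H of the 3‑O‑benzyl‑7‑O‑methyl flavonol by para attack of the 5‑phenoxide on dibutanoyl peroxide.
- The two ethers (7‑O–CH3 and 3‑O–CH2Ph) ⇒ galangin, by acidity‑ordered O‑alkylation in one flask.
- Rings: none is built. Ring A, the pyranone ring C and the phenyl ring B are all bought with galangin, a catalogue natural flavonol.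

Assumption 1: the target has no stereocentre and no isolable atropisomer, so it is made as the single achiral compound drawn.
Assumption 2: dibutanoyl peroxide counts as a reagent; it is a known diacyl peroxide made in one operation from butanoyl chloride and alkaline H2O2 and is handled only as a cold, titrated toluene solution.

**Step 1**
Reactants: 1 galangin (3,5,7‑trihydroxy‑2‑phenyl‑4H‑chromen‑4‑one)
Product: 3 3‑(benzyloxy)‑5‑hydroxy‑7‑methoxy‑2‑phenyl‑4H‑chromen‑4‑one, via izalpinin 2 (not isolated)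
Conditions: MeI (1.0 equiv), K2CO3 (1.05 equiv), DMF, 0 °C → rt; then BnBr (1.2 equiv), K2CO3 (1.5 equiv), 40 °C
Reagents that add atoms: iodomethane, CI; benzyl bromide, BrCc1ccccc1
Why: Sequential Williamson etherification in which the most acidic 7‑OH takes the single equivalent of MeI first, the 3‑OH then takes the benzyl group, and the strongly chelated 5‑OH stays free; no stereocenter is formed.

**Step 2**
Reactants: 3 3‑(benzyloxy)‑5‑hydroxy‑7‑methoxy‑2‑phenyl‑4H‑chromen‑4‑one
Product: 5 3‑(benzyloxy)‑5‑hydroxy‑7‑methoxy‑4‑oxo‑2‑phenyl‑4H‑chromen‑8‑yl butanoate, via 8H‑dienone butanoate 4 (not isolated)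
Conditions: KOt‑Bu (0.98 equiv), 18‑crown‑6 (1.1 equiv), THF, −40 °C; (n‑PrCO2)2 (1.2 equiv), −40 → 0 °C, dark; then 1 M HCl
Reagents that add atoms: dibutanoyl peroxide, CCCC(=O)OOC(=O)CCC
Why: Proposed new method: an acyloxy‑transfer variant of the Elbs oxidation — the crown‑separated potassium 5‑phenoxide of 3 attacks a peroxide oxygen of dibutanoyl peroxide through its para carbon C8 (the carbon that peroxydisulfate attacks in 5‑hydroxyflavones), butanoate leaves, and dienone 4 (racemic at C8, a centre erased at once) tautomerises to the phenol, so the aryl C8–O bond and the ester arrive together; C6 attack is disfavoured because deprotonation and the crown ether remove the hydrogen‑bond and cation templates that steer diacyl peroxides ortho in neutral phenols, O‑acylation of the chelated 5‑oxygen is slow and reversible (perbutanoate re‑attacks the activated aryl ester), and the closest known reaction types are the Elbs persulfate oxidation of phenolates and the α‑acyloxylation of enolates by diacyl peroxides.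

**Step 3**
Reactants: 5 3‑(benzyloxy)‑5‑hydroxy‑7‑methoxy‑4‑oxo‑2‑phenyl‑4H‑chromen‑8‑yl butanoate
Product: 6 3,5‑dihydroxy‑7‑methoxy‑4‑oxo‑2‑phenyl‑4H‑chromen‑8‑yl butanoate (target)
Conditions: H2 (1 atm), 10% Pd/C, EtOAc, rt
Reagents that add atoms: none
Why: Catalytic hydrogenolysis of the benzyl ether frees the 3‑OH while the aryl butanoate, the aryl methyl ether and the tetrasubstituted C2=C3 bond of the pyranone are untouched; the product has no stereocenter.

**Compound list**
1 | galangin (3,5,7‑trihydroxy‑2‑phenyl‑4H‑chromen‑4‑one) | O=c1c(O)c(-c2ccccc2)oc2cc(O)cc(O)c12 | starting material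
2 | izalpinin (3,5‑dihydroxy‑7‑methoxy‑2‑phenyl‑4H‑chromen‑4‑one) | COc1cc(O)c2c(=O)c(O)c(-c3ccccc3)oc2c1 | intermediate (not isolated)
3 | 3‑(benzyloxy)‑5‑hydroxy‑7‑methoxy‑2‑phenyl‑4H‑chromen‑4‑one | COc1cc(O)c2c(=O)c(OCc3ccccc3)c(-c3ccccc3)oc2c1 | intermediate
4 | 3‑(benzyloxy)‑7‑methoxy‑4,5‑dioxo‑2‑phenyl‑5,8‑dihydro‑4H‑chromen‑8‑yl butanoate (racemic at C8, transient) | CCCC(=O)OC1C(OC)=CC(=O)C2=C1OC(-c1ccccc1)=C(OCc1ccccc1)C2=O | intermediate (not isolated)
5 | 3‑(benzyloxy)‑5‑hydroxy‑7‑methoxy‑4‑oxo‑2‑phenyl‑4H‑chromen‑8‑yl butanoate | CCCC(=O)Oc1c(OC)cc(O)c2c(=O)c(OCc3ccccc3)c(-c3ccccc3)oc12 | intermediate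
6 | 3,5‑dihydroxy‑7‑methoxy‑4‑oxo‑2‑phenyl‑4H‑chromen‑8‑yl butanoate (achiral) | CCCC(=O)Oc1c(OC)cc(O)c2c(=O)c(O)c(-c3ccccc3)oc12 | target

**Totals**
Total step count: 3. Longest linear sequence: 3 (fully linear).

**Steps most likely to fail**

Step 2 (the proposed new C8–H butanoyloxylation) is the most likely to fail. Possible failures are C6 attack, 5‑O‑acylation, electron‑transfer decomposition of the peroxide, or low conversion of the stabilised phenoxide. The fallback uses known chemistry, sets out from 3 and comes back at 5. Elbs persulfate oxidation of 3 (K2S2O8, aqueous KOH, pyridine, rt) gives potassium 3‑(benzyloxy)‑5‑hydroxy‑7‑methoxy‑4‑oxo‑2‑phenyl‑4H‑chromen‑8‑yl sulfate F4. Hydrolysis of this sulfate ester (dilute HCl, Na2SO3, 80 °C) gives 3‑(benzyloxy)‑5,8‑dihydroxy‑7‑methoxy‑2‑phenyl‑4H‑chromen‑4‑one F5. Butanoic anhydride (1.05 equiv) in pyridine at 0 °C then acylates the free 8‑OH in preference to the chelated 5‑OH and gives 5.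

Step 1 (one‑flask 7‑O‑methylation then 3‑O‑benzylation) is the next most likely to fail. The risk is partial 3‑O‑methylation, or 5‑O‑benzylation if pushed. The fallback replaces acidity control by protecting‑group control, sets out from 1 and comes back at 3, passing through 2, which is now isolated. Ac2O in pyridine gives galangin triacetate F1. PhSH and imidazole in NMP at 0 °C remove only the 7‑acetate and give 7‑hydroxy‑4‑oxo‑2‑phenyl‑4H‑chromene‑3,5‑diyl diacetate F2. Mitsunobu methylation (MeOH, PPh3, DIAD, THF) gives 7‑methoxy‑4‑oxo‑2‑phenyl‑4H‑chromene‑3,5‑diyl diacetate F3. Methanolysis (K2CO3, MeOH, rt) gives 2, and BnBr with K2CO3 in refluxing acetone gives 3.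

Step 3 (hydrogenolysis) is the least risky. Possible failures are slow cleavage of the hindered benzyl ether or partial reduction of ring C. The fallback replaces reduction by Lewis‑acid dealkylation, sets out from 5 and comes back at 6: BCl3 with pentamethylbenzene as benzyl‑cation scavenger in CH2Cl2 at −78 °C, where the 3‑O‑benzyl group next to the C4 carbonyl cleaves while the 7‑OMe and the aryl ester survive. It makes no new compound (F0).

**Further compounds**
F1 | step 1 | 4‑oxo‑2‑phenyl‑4H‑chromene‑3,5,7‑triyl triacetate (galangin triacetate) | CC(=O)Oc1cc(OC(C)=O)c2c(=O)c(OC(C)=O)c(-c3ccccc3)oc2c1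
F2 | step 1 | 7‑hydroxy‑4‑oxo‑2‑phenyl‑4H‑chromene‑3,5‑diyl diacetate | CC(=O)Oc1cc(O)cc2oc(-c3ccccc3)c(OC(C)=O)c(=O)c12
F3 | step 1 | 7‑methoxy‑4‑oxo‑2‑phenyl‑4H‑chromene‑3,5‑diyl diacetate | COc1cc(OC(C)=O)c2c(=O)c(OC(C)=O)c(-c3ccccc3)oc2c1
F4 | step 2 | potassium 3‑(benzyloxy)‑5‑hydroxy‑7‑methoxy‑4‑oxo‑2‑phenyl‑4H‑chromen‑8‑yl sulfate | COc1cc(O)c2c(=O)c(OCc3ccccc3)c(-c3ccccc3)oc2c1OS(=O)(=O)[O-].[K+]
F5 | step 2 | 3‑(benzyloxy)‑5,8‑dihydroxy‑7‑methoxy‑2‑phenyl‑4H‑chromen‑4‑one | COc1cc(O)c2c(=O)c(OCc3ccccc3)c(-c3ccccc3)oc2c1O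
F0 | step 3 | none | none
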